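The target holds one ring, a 5,6-dihydro-2H-pyran-2-one (O1, C2(=O), C3, C4, C5, C6). C3 carries a homoprenyl group. C6 carries an alkenyl chain whose first carbon C1' bears CH2OAc and is doubly bonded to C2'.
Enabling feature: O1–C2(=O) is one CO2 molecule held between vinylic C3 (cis to C5 across C3=C4) and C6. C6 is allylic to C1'=C2', so C6–C1'–C2' can act as an η3-allyl cation and C3 as an alkenyl anion.
Key disconnection: CO2 is taken out. C3 becomes a (Z)-alkenyl iodide and the leaving oxygen is moved to C2', giving an acyclic (S)-allylic tert-butyl carbonate with a C1'=C6 double bond. In the forward direction, Li/CO2 then Pd(0) closes the only ring, sets C6 and creates the (E)-C1'=C2' alkene in one operation.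
The precursor is assembled from nerol (cleaved to the C2' aldehyde), propargyl alcohol (used twice: CH2O/C1'/C6 and C5/C4/C3) and homoprenyl bromide. The bonds made are C1'–C2' (alkenylzinc + aldehyde), C6–C5 (copper acetylide + allyl bromide) and one acetylide alkylation.
The carbinol configuration comes from a CBS reduction. The endgame is TBS-to-acetate exchange and TBDPS removal.

Key step: step 13

Remark: acyclic compounds 14–21 are numbered along their C16 chain from the silyloxy terminus (C1). Chain C6, C7, C8, C9, C10 and C11 become C2', C1', C6, C5, C4 and C3 of the lactone.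

Step 1
Reactants: 1 prop-2-yn-1-ol; 2 5-bromo-2-methylpent-2-ene
Product: 3 7-methyloct-6-en-2-yn-1-ol
Conditions: 1, n-BuLi (2.1 equiv), THF/DMPU, −78 to 0 °C; then 2, 0 °C to rt
Reagents that add atoms: none
Why: Acetylide alkylation (SN2) of the propargyl alcohol dianion occurs at carbon, the more nucleophilic site, on an unhindered primary bromide.

Step 2
Reactants: 3 7-methyloct-6-en-2-yn-1-ol
Product: 5 (2Z)-3-iodo-7-methylocta-2,6-dien-1-ol, via cyclic alkenylalanate 4 (not isolated)
Conditions: Red-Al (1.5 equiv), THF, 0 °C to rt; then I2, −78 to 0 °C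
Reagents that add atoms: iodine, II
Why: Hydroxyl-directed trans-hydroalumination puts aluminium on the distal alkyne carbon inside a five-membered alanate ring, and iodinolysis with retention fixes iodine cis to CH2OH, the geometry later needed for ring C3=C4.

Step 3
Reactants: 5 (2Z)-3-iodo-7-methylocta-2,6-dien-1-ol
Product: 6 (2Z)-1-bromo-3-iodo-7-methylocta-2,6-diene
Conditions: CBr4, PPh3, CH2Cl2, 0 °C
Reagents that add atoms: carbon tetrabromide, BrC(Br)(Br)Br
Why: The Appel reaction substitutes the primary allylic hydroxyl by SN2 under neutral conditions, leaving the alkenyl iodide and both alkene geometries untouched.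

Step 4
Reactants: 6 (2Z)-1-bromo-3-iodo-7-methylocta-2,6-diene; 1 prop-2-yn-1-ol
Product: 7 (5Z)-6-iodo-10-methylundeca-5,9-dien-2-yn-1-ol
Conditions: CuI (10 mol %), n-Bu4NBr (10 mol %), K2CO3, DMF, rt
Reagents that add atoms: none
Why: Copper(I)-acetylide allylation attacks the primary allylic carbon (SN2) because the fully substituted γ-carbon blocks SN2', and an alkenyl iodide does not couple with copper acetylides at room temperature.

Step 5
Reactants: 8 nerol
Product: 9 neryl tert-butyldiphenylsilyl ether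
Conditions: TBDPSCl, imidazole, CH2Cl2, rt
Reagents that add atoms: tert-butyl(chloro)diphenylsilane, CC(C)(C)[Si](Cl)(c1ccccc1)c1ccccc1
Why: Silyl ether formation gives a protecting group that withstands organometallics, oxidants and the later selective TBS cleavage.

Step 6
Reactants: 9 neryl tert-butyldiphenylsilyl ether
Product: 10 rac-6,7-epoxyneryl tert-butyldiphenylsilyl ether
Conditions: mCPBA (1.0 equiv), CH2Cl2, −20 to 0 °C
Reagents that add atoms: 3-chloroperoxybenzoic acid, OOC(=O)c1cccc(Cl)c1
Why: Prilezhaev epoxidation prefers the remote, more electron-rich 6,7-alkene over the 2,3-alkene, which the allylic silyloxy group deactivates and shields, and the racemic new centre is destroyed in step 7.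

Step 7
Reactants: 10 rac-6,7-epoxyneryl tert-butyldiphenylsilyl ether
Product: 11 (4Z)-6-[(tert-butyldiphenylsilyl)oxy]-4-methylhex-4-enal
Conditions: H5IO6, THF/Et2O, 0 °C
Reagents that add atoms: none
Why: Periodic acid opens the epoxide to the glycol and cleaves it in the same flask (Malaprade-type cleavage) without touching the Z-alkene.

Step 8
Reactants: 7 (5Z)-6-iodo-10-methylundeca-5,9-dien-2-yn-1-ol; 11 (4Z)-6-[(tert-butyldiphenylsilyl)oxy]-4-methylhex-4-enal
Product: 14 rac-(2Z,7E,10Z)-1-[(tert-butyldiphenylsilyl)oxy]-7-(hydroxymethyl)-11-iodo-3,15-dimethylhexadeca-2,7,10,14-tetraen-6-ol, via alkenylzirconocene 12 (not isolated), via alkenylzinc 13 (not isolated)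
Conditions: 7, MeLi (1.0 equiv), THF, −78 °C; Cp2Zr(H)Cl, rt; Me2Zn, −65 °C; then 11, 0 °C
Reagents that add atoms: none
Why: Alkoxide-directed syn-hydrozirconation should place Zr on the alkyne carbon next to CH2OLi, and Zr-to-Zn transmetalation followed by 1,2-addition of the alkenylzinc to the aldehyde gives the (7E)-allylic alcohol with retention of alkene geometry, the C6 carbinol centre forming racemic and being corrected in steps 10 and 11.

Step 9
Reactants: 14 rac-(2Z,7E,10Z)-1-[(tert-butyldiphenylsilyl)oxy]-7-(hydroxymethyl)-11-iodo-3,15-dimethylhexadeca-2,7,10,14-tetraen-6-ol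
Product: 15 rac-(2Z,7E,10Z)-7-{[(tert-butyldimethylsilyl)oxy]methyl}-1-[(tert-butyldiphenylsilyl)oxy]-11-iodo-3,15-dimethylhexadeca-2,7,10,14-tetraen-6-ol
Conditions: TBSCl (1.05 equiv), imidazole, CH2Cl2, 0 °C
Reagents that add atoms: tert-butyl(chloro)dimethylsilane, CC(C)(C)[Si](C)(C)Cl
Why: Selective silylation works because the primary allylic hydroxyl reacts much faster than the flanked secondary one.

Step 10
Reactants: 15 rac-(2Z,7E,10Z)-7-{[(tert-butyldimethylsilyl)oxy]methyl}-1-[(tert-butyldiphenylsilyl)oxy]-11-iodo-3,15-dimethylhexadeca-2,7,10,14-tetraen-6-ol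
Product: 16 (2Z,7E,10Z)-7-{[(tert-butyldimethylsilyl)oxy]methyl}-1-[(tert-butyldiphenylsilyl)oxy]-11-iodo-3,15-dimethylhexadeca-2,7,10,14-tetraen-6-one
Conditions: Dess–Martin periodinane, CH2Cl2, 0 °C to rt
Reagents that add atoms: none
Why: Dess–Martin oxidation erases the racemic centre under nearly neutral conditions that should not pull the skipped diene into conjugation.

Step 11
Reactants: 16 (2Z,7E,10Z)-7-{[(tert-butyldimethylsilyl)oxy]methyl}-1-[(tert-butyldiphenylsilyl)oxy]-11-iodo-3,15-dimethylhexadeca-2,7,10,14-tetraen-6-one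
Product: 17 (6S,2Z,7E,10Z)-7-{[(tert-butyldimethylsilyl)oxy]methyl}-1-[(tert-butyldiphenylsilyl)oxy]-11-iodo-3,15-dimethylhexadeca-2,7,10,14-tetraen-6-ol
Conditions: (R)-Me-CBS (20 mol %), catecholborane, toluene, −78 °C
Reagents that add atoms: none
Why: In the CBS reduction the α-branched alkenyl flank acts as the large group and the unbranched CH2 flank as the small one, so the (R)-oxazaborolidine should deliver hydride 1,2-selectively to give the (6S)-alcohol.

Step 12
Reactants: 17 (6S,2Z,7E,10Z)-7-{[(tert-butyldimethylsilyl)oxy]methyl}-1-[(tert-butyldiphenylsilyl)oxy]-11-iodo-3,15-dimethylhexadeca-2,7,10,14-tetraen-6-ol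
Product: 18 tert-butyl (6S,2Z,7E,10Z)-7-{[(tert-butyldimethylsilyl)oxy]methyl}-1-[(tert-butyldiphenylsilyl)oxy]-11-iodo-3,15-dimethylhexadeca-2,7,10,14-tetraen-6-yl carbonate
Conditions: Boc2O, DMAP (20 mol %), CH2Cl2, rt
Reagents that add atoms: di-tert-butyl dicarbonate, CC(C)(C)OC(=O)OC(=O)OC(C)(C)C
Why: DMAP-catalysed O-acylation leaves the configuration untouched and installs a leaving group hindered enough to survive brief contact with an organolithium yet easily ionised by Pd(0).

Step 13
Reactants: 18 tert-butyl (6S,2Z,7E,10Z)-7-{[(tert-butyldimethylsilyl)oxy]methyl}-1-[(tert-butyldiphenylsilyl)oxy]-11-iodo-3,15-dimethylhexadeca-2,7,10,14-tetraen-6-yl carbonate; 19 carbon dioxide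
Product: 22 (6R)-6-[(2E,6Z)-1-[(tert-butyldimethylsilyl)oxy]-8-[(tert-butyldiphenylsilyl)oxy]-6-methylocta-2,6-dien-2-yl]-3-(4-methylpent-3-en-1-yl)-5,6-dihydro-2H-pyran-2-one, via alkenyllithium 20 (not isolated), via lithium carboxylate 21 (not isolated)
Conditions: t-BuLi (2.05 equiv), Et2O, −78 °C, 10 min; dry CO2, −78 °C to rt; then Pd2(dba)3·CHCl3 (2.5 mol %), dppe (6 mol %), THF, CO2 balloon, rt to 40 °C
Reagents that add atoms: none
Why: Iodine–lithium exchange (retention at sp2 carbon) outruns attack on the hindered carbonate, and alkenyllithium 20 adds to CO2 to make the C–C bond, giving carboxylate 21 with its CO2 group held cis to chain C9. Pd(0) then ionises the allylic carbonate anti to the leaving group to a syn,syn-η3-allyl over chain C6–C7–C8, and the carboxylate oxygen attacks C8 anti to palladium (Tsuji–Trost allylic esterification; the closest one-step relative is the Pd-catalysed butadiene/CO2 telomerisation, where an allyl-palladium carboxylate closes the same O–C(allyl) bond of a δ-lactone). The ring closes 6-exo at the allyl terminus, and attack at chain C6 would need an eight-membered ring containing a trans alkene, so ring size secures the regiochemistry. Two inversions amount to a suprafacial 1,3-transfer, so the CBS-derived (6S) centre of the (7E)-carbonate places oxygen on the same face at C8 and gives (R), while the syn position of the C5 chain on the allyl unit gives the E-alkene with CH2OTBS cis to that chain. Leakage through the anti-allyl isomer would give the Z-alkene with the opposite centre, a separable geometric isomer and not the enantiomer. The step needs cyclisation to be faster than proton loss from doubly allylic C9 and faster than Pd(0)/Pd(II) allyl exchange, which the intramolecular nucleophile, chelating dppe, low Pd loading and LiI (favouring external attack) support, and the CO2 atmosphere masks LiOt-Bu as its carbonate so the base-sensitive lactone survives.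

Step 14
Reactants: 22 (6R)-6-[(2E,6Z)-1-[(tert-butyldimethylsilyl)oxy]-8-[(tert-butyldiphenylsilyl)oxy]-6-methylocta-2,6-dien-2-yl]-3-(4-methylpent-3-en-1-yl)-5,6-dihydro-2H-pyran-2-one
Product: 23 (6R)-6-[(2E,6Z)-8-[(tert-butyldiphenylsilyl)oxy]-1-hydroxy-6-methylocta-2,6-dien-2-yl]-3-(4-methylpent-3-en-1-yl)-5,6-dihydro-2H-pyran-2-one
Conditions: HF·pyridine, pyridine, THF, 0 °C
Reagents that add atoms: none
Why: Buffered fluoride desilylation cleaves the primary TBS ether well before the more robust TBDPS ether and leaves the lactone and its allylic C–O bond untouched.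

Step 15
Reactants: 23 (6R)-6-[(2E,6Z)-8-[(tert-butyldiphenylsilyl)oxy]-1-hydroxy-6-methylocta-2,6-dien-2-yl]-3-(4-methylpent-3-en-1-yl)-5,6-dihydro-2H-pyran-2-one
Product: 24 (2E,6Z)-8-[(tert-butyldiphenylsilyl)oxy]-6-methyl-2-[(2R)-5-(4-methylpent-3-en-1-yl)-6-oxo-3,6-dihydro-2H-pyran-2-yl]octa-2,6-dien-1-yl acetate
Conditions: Ac2O, pyridine, DMAP (cat.), CH2Cl2, 0 °C
Reagents that add atoms: acetic anhydride, CC(=O)OC(C)=O
Why: DMAP-catalysed acetylation of the only free hydroxyl uses a base too weak to deprotonate the γ-position of the lactone.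

Step 16
Reactants: 24 (2E,6Z)-8-[(tert-butyldiphenylsilyl)oxy]-6-methyl-2-[(2R)-5-(4-methylpent-3-en-1-yl)-6-oxo-3,6-dihydro-2H-pyran-2-yl]octa-2,6-dien-1-yl acetate
Product: 25 (2E,6Z)-8-hydroxy-6-methyl-2-[(2R)-5-(4-methylpent-3-en-1-yl)-6-oxo-3,6-dihydro-2H-pyran-2-yl]octa-2,6-dien-1-yl acetate (target)
Conditions: HF·pyridine (excess), THF, rt
Reagents that add atoms: none
Why: Prolonged acidic-fluoride desilylation removes the TBDPS ether without the basic conditions that could hydrolyse the acetate or open the lactone by elimination.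

Compound list
1 | prop-2-yn-1-ol | C#CCO | starting material
2 | 5-bromo-2-methylpent-2-ene | CC(C)=CCCBr | starting material
3 | 7-methyloct-6-en-2-yn-1-ol | CC(C)=CCCC#CCO | intermediate
4 | sodium cyclic alkenylalanate (five-membered O–Al–C ring, two 2-methoxyethoxy ligands) | [Na+].COCCO[Al-]1(OCCOC)OCC=C1CCC=C(C)C | intermediate
5 | (2Z)-3-iodo-7-methylocta-2,6-dien-1-ol | OC/C=C(\I)CCC=C(C)C | intermediate
6 | (2Z)-1-bromo-3-iodo-7-methylocta-2,6-diene | BrC/C=C(\I)CCC=C(C)C | intermediate
7 | (5Z)-6-iodo-10-methylundeca-5,9-dien-2-yn-1-ol | OCC#CC/C=C(\I)CCC=C(C)C | intermediate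
8 | nerol, (2Z)-3,7-dimethylocta-2,6-dien-1-ol | CC(C)=CCC/C(C)=C\CO | starting material
9 | neryl tert-butyldiphenylsilyl ether | CC(C)=CCC/C(C)=C\CO[Si](c1ccccc1)(c1ccccc1)C(C)(C)C | intermediate
10 | rac-6,7-epoxyneryl tert-butyldiphenylsilyl ether | CC1(C)OC1CC/C(C)=C\CO[Si](c1ccccc1)(c1ccccc1)C(C)(C)C | intermediate
11 | (4Z)-6-[(tert-butyldiphenylsilyl)oxy]-4-methylhex-4-enal | O=CCC/C(C)=C\CO[Si](c1ccccc1)(c1ccccc1)C(C)(C)C | intermediate
12 | alkenylzirconocene chloride, lithium alkoxide (Zr on the carbon next to CH2OLi, cis to the new vinylic H; Cp rings drawn σ-bonded) | [Li]OC/C(=C\C/C=C(\I)CCC=C(C)C)[Zr](Cl)(C1C=CC=C1)C1C=CC=C1 | intermediate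
13 | alkenyl(methyl)zinc, lithium alkoxide (same geometry as 12) | [Li]OC/C(=C\C/C=C(\I)CCC=C(C)C)[Zn]C | intermediate
14 | rac-(2Z,7E,10Z)-1-[(tert-butyldiphenylsilyl)oxy]-7-(hydroxymethyl)-11-iodo-3,15-dimethylhexadeca-2,7,10,14-tetraen-6-ol | OC/C(=C\C/C=C(\I)CCC=C(C)C)C(O)CC/C(C)=C\CO[Si](c1ccccc1)(c1ccccc1)C(C)(C)C | intermediate
15 | rac-7-(TBS-oxymethyl) analogue of 14 | CC(C)(C)[Si](C)(C)OC/C(=C\C/C=C(\I)CCC=C(C)C)C(O)CC/C(C)=C\CO[Si](c1ccccc1)(c1ccccc1)C(C)(C)C | intermediate
16 | 6-ketone (cross-conjugation-free enone) derived from 15 | CC(C)(C)[Si](C)(C)OC/C(=C\C/C=C(\I)CCC=C(C)C)C(=O)CC/C(C)=C\CO[Si](c1ccccc1)(c1ccccc1)C(C)(C)C | intermediate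
17 | (6S)-allylic alcohol | CC(C)(C)[Si](C)(C)OC/C(=C\C/C=C(\I)CCC=C(C)C)[C@@H](O)CC/C(C)=C\CO[Si](c1ccccc1)(c1ccccc1)C(C)(C)C | intermediate
18 | (6S)-allylic tert-butyl carbonate | CC(C)(C)[Si](C)(C)OC/C(=C\C/C=C(\I)CCC=C(C)C)[C@@H](OC(=O)OC(C)(C)C)CC/C(C)=C\CO[Si](c1ccccc1)(c1ccccc1)C(C)(C)C | intermediate
19 | carbon dioxide | O=C=O | starting material
20 | alkenyllithium (Li in place of I, geometry retained) | CC(C)(C)[Si](C)(C)OC/C(=C\C/C=C(\[Li])CCC=C(C)C)[C@@H](OC(=O)OC(C)(C)C)CC/C(C)=C\CO[Si](c1ccccc1)(c1ccccc1)C(C)(C)C | intermediate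
21 | lithium (Z)-alkenecarboxylate (CO2Li cis to chain C9) | [Li+].CC(C)(C)[Si](C)(C)OC/C(=C\C/C=C(\C(=O)[O-])CCC=C(C)C)[C@@H](OC(=O)OC(C)(C)C)CC/C(C)=C\CO[Si](c1ccccc1)(c1ccccc1)C(C)(C)C | intermediate
22 | (6R)-lactone, bis-silyl ether | CC(C)(C)[Si](C)(C)OC/C(=C\CC/C(C)=C\CO[Si](c1ccccc1)(c1ccccc1)C(C)(C)C)[C@H]1CC=C(CCC=C(C)C)C(=O)O1 | intermediate
23 | (6R)-lactone, free CH2OH on C1', TBDPS ether retained | OC/C(=C\CC/C(C)=C\CO[Si](c1ccccc1)(c1ccccc1)C(C)(C)C)[C@H]1CC=C(CCC=C(C)C)C(=O)O1 | intermediate
24 | (6R)-lactone acetate, TBDPS ether retained | CC(=O)OC/C(=C\CC/C(C)=C\CO[Si](c1ccccc1)(c1ccccc1)C(C)(C)C)[C@H]1CC=C(CCC=C(C)C)C(=O)O1 | intermediate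
25 | (2E,6Z)-8-hydroxy-6-methyl-2-[(2R)-5-(4-methylpent-3-en-1-yl)-6-oxo-3,6-dihydro-2H-pyran-2-yl]octa-2,6-dien-1-yl acetate | CC(=O)OC/C(=C\CC/C(C)=C\CO)[C@H]1CC=C(CCC=C(C)C)C(=O)O1 | target

Total step count: 16. Longest linear sequence: 13 steps (steps 1–4 and 8–16, from prop-2-yn-1-ol).

Steps most likely to fail

Step 13. After ionisation the allyl-palladium stage may lose a proton from the doubly allylic chain C9 faster than the carboxylate closes. Allyl exchange between Pd(0) and Pd(II), or reaction through the anti-allyl isomer, may also erode the chirality transfer.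
- The fallback avoids any allyl-metal species and sets out from alcohol 17.
- t-BuLi (3 equiv), CO2 and mild acidification give the hydroxy acid F1.
- Catalytic triphenylsilyl perrhenate in Et2O at low temperature shifts the hydroxyl suprafacially from C6 to C8 through a chair-like perrhenate ester (rhenium-oxo catalysed 1,3-transposition of allylic alcohols).
- The transposed δ-hydroxy (Z)-enoic acid F2 is drained from the equilibrium by spontaneous lactonisation, which comes back to the route at 22.

Step 8. Hydrozirconation may place zirconium on the distal alkyne carbon, or the hindered alkenylzinc may add sluggishly.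
- The fallback makes the regiochemistry electronic and sets out from bromide 6.
- Copper(I)-mediated coupling with methyl propiolate gives the skipped enynoate F3.
- Conjugate syn-hydroalumination with DIBAL-H/NMO, followed in the same flask by aldehyde 11, gives the (Z)-α-alkylidene-β-hydroxy ester F4.
- DIBAL-H reduction of the ester comes back to the route at diol 14.

Step 11. The catalyst may discriminate poorly between two long-chain ketone flanks, or the skipped diene may drift into conjugation at the enone stage.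
- The fallback avoids the ketone and sets the carbinol centre during C–C bond formation, setting out from 7 and 11.
- The hydrozirconation/zinc sequence of step 8 is run with lithium salts sequestered and with the appropriate enantiomer of a β-amino alcohol ligand (MIB type) on zinc, to give the (6S)-diol F5.
- Silylation as in step 9 comes back to the route at 17, and steps 10 and 11 are omitted.

Further compounds
F1 | step 13 | (6S)-hydroxy acid (CO2H in place of I of 17, cis to chain C9) | CC(C)(C)[Si](C)(C)OC/C(=C\C/C=C(\C(=O)O)CCC=C(C)C)[C@@H](O)CC/C(C)=C\CO[Si](c1ccccc1)(c1ccccc1)C(C)(C)C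
F2 | step 13 | transposed (8R)-δ-hydroxy (Z)-enoic acid with (6E)-alkene | CC(C)(C)[Si](C)(C)OC/C(=C\CC/C(C)=C\CO[Si](c1ccccc1)(c1ccccc1)C(C)(C)C)[C@H](O)C/C=C(\C(=O)O)CCC=C(C)C
F3 | step 8 | methyl (5Z)-6-iodo-10-methylundeca-5,9-dien-2-ynoate | COC(=O)C#CC/C=C(\I)CCC=C(C)C
F4 | step 8 | rac-(Z)-α-alkylidene-β-hydroxy methyl ester (CO2Me in place of CH2OH of 14) | COC(=O)/C(=C\C/C=C(\I)CCC=C(C)C)C(O)CC/C(C)=C\CO[Si](c1ccccc1)(c1ccccc1)C(C)(C)C
F5 | step 11 | (6S)-enantiomer of diol 14 | OC/C(=C\C/C=C(\I)CCC=C(C)C)[C@@H](O)CC/C(C)=C\CO[Si](c1ccccc1)(c1ccccc1)C(C)(C)C
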